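**The unit.** A percent of the substrate charged is my unit, and substrate is the limiting reagent. I book each percent as substrate, as target, or as a remainder that no reading reaches.

| flask | substrate | catalyst | remark | time |
|---|---|---|---|---|
| eta | 0.10 M | 0.28 mM | run made earlier |  |
| epsilon | 0.10 M | 0.44 mM | run made earlier |  |
| flask | 0.10 M | 0.20 mM |  | 25 min |

- eta (time / min: target / %): 1.33: 27; 2.50: 33; 5.00: 33; 12.0: 19; 25.0: 5
- epsilon (time / min: target / %): 1.33: 32; 2.50: 43; 5.00: 39; 12.0: 13; 25.0: 5

(readings scatter by 2 percentage points)



* the moment within 25 min at which there is most target
* the amount of target, in percent of the substrate charged, at that time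

**The ratio.** Let s, a selectivity factor, be the rate constant for making target over that for using it up, so time drops out. I assume a chain of first-order steps. At its peak, making equals using, so target over substrate equals s. For s near one, the peak fraction is about e raised to minus the mean of one and the inverse of s.

The highest readings, 33% in eta and 43% in epsilon, give s of 0.821 and 1.45. I take s as proportional to catalyst and pool both runs into c*, the catalyst charge at which making equals using: 0.316 mM.

**The ledger.** For this flask, s is 0.632. At the peak I book 27.5% as target, 43.5% as substrate and 29.0% as the remainder. The ratio carries no time, so I commit to none.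

**The forecast.** It gives 30% at 3.8 min, noting that “The peak is higher with more catalyst”. My height is lower.

**The flask.** The flask peaks at 31.3% at 4.74 min, later than the forecast's time, with 47.1% substrate and 20.6% over-reaction product beside it.

    substrate + catalyst ⇌ catalyst + target (K = 1.90, k = 16.2 L mol⁻¹ s⁻¹)
    substrate → side product (k = 5.22 × 10⁻⁵ s⁻¹)
    target → over-reaction product (k = 0.00317 s⁻¹)

Target over substrate at that peak is 0.665, beside the s of 0.632 reckoned from c*. A neighbouring flask charged with 0.500 mM catalyst has s of 1.58, which books a peak of 44.2%, and that flask reaches 43.0%.

(All runs come from a simulation with constants of no real substance, and the scatter is random.)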